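## Retrosynthetic overview

- Endgame on the closed trans-fused 5/7 core: the C4 ketone (carried as a dimethyl ketal) takes the isopropyl group last, the C2 ketone is reduced and acetylated, and the C10 silyl ether is removed at the end.
- Seven-membered ring (formed last): C1–C10 bond by reductive aldol cyclisation of a cyclopentenone that carries an α,β-epoxy aldehyde side chain (hydride to C5, enolate carbon C1 to the aldehyde).
- Oxirane: Shi epoxidation of the E-trisubstituted side-chain olefin before ring closure, because a trans-fused oxirane cannot be made from a cycloheptene.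
- C6 ester: amine-catalysed γ-acyloxylation of the achiral enone installs the 3,4-dimethoxybenzoate and the first stereocentre.
- Five-membered ring comes preformed from 3-methylcyclopentane-1,2,4-trione; the C6–C10 chain (from (E)-3-methylpent-2-en-4-yn-1-ol) is attached by Stork–Danheiser addition/transposition.

Assumption and notation: the SMILES is read literally, i.e. C7 and C10 are trans on the C8–C9 oxirane (a trans-fused epoxide on the seven-membered ring). Core locants C1–C10 (C1 methyl-bearing ring-fusion carbon, C2 acetoxy, C3 CH2, C4 isopropyl carbinol, C5 ring-fusion CH, C6 aroyloxy, C7 CH2, C8/C9 oxirane, C10 carbinol) are used for all bicyclic intermediates; CIP letters at C1 change with substituent priorities, not with geometry.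

## Route

Step 1
Reactants: 1 (2E)-3-methylpent-2-en-4-yn-1-ol
Product: 2 (2E)-3-methylpenta-2,4-dien-1-ol
Conditions: H2 (1 atm), Pd/CaCO3 poisoned with Pb(OAc)2, quinoline, EtOAc, 0 °C
Reagents that add atoms: none
Why: Lindlar semi-hydrogenation stops the terminal alkyne at the vinyl stage and leaves the E-trisubstituted olefin untouched (no stereocentre formed).

Step 2
Reactants: 2 (2E)-3-methylpenta-2,4-dien-1-ol
Product: 4 (2E)-5-iodo-3-methylpent-2-en-1-ol, via bis-9-BBN borane adduct 3 (not isolated)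
Conditions: 9-BBN (2.1 equiv), THF, 0 → 25 °C; then NaOMe, I2, MeOH, 0 °C
Reagents that add atoms: iodine, [I][I]
Why: Anti-Markovnikov hydroboration by 9-BBN occurs only at the terminal vinyl carbon (one equivalent is consumed by the OH), and Brown iodinolysis converts the primary C–B bond into C–I.

Step 3
Reactants: 5 2-hydroxy-3-methylcyclopent-2-ene-1,4-dione (enol form of 3-methylcyclopentane-1,2,4-trione)
Product: 6 3,5,5-trimethoxy-2-methylcyclopent-2-en-1-one
Conditions: HC(OMe)3, MeOH, TsOH·H2O (cat.), 50 °C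
Reagents that add atoms: trimethyl orthoformate, COC(OC)OC; methanol, CO
Why: Acid-catalysed ketalisation takes the isolated, most electrophilic carbonyl, and enol-ether formation then occurs at the carbonyl remote from the new quaternary ketal carbon, as with 4,4-disubstituted cyclic 1,3-diones.

Step 4
Reactants: 4 (2E)-5-iodo-3-methylpent-2-en-1-ol; 6 3,5,5-trimethoxy-2-methylcyclopent-2-en-1-one
Product: 9 3-[(3E)-5-hydroxy-3-methylpent-3-en-1-yl]-4,4-dimethoxy-2-methylcyclopent-2-en-1-one, via dilithio alkoxide 7 (not isolated), via dilithium carbinolate adduct 8 (not isolated)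
Conditions: t-BuLi (3.1 equiv), Et2O, −78 °C; then 6, THF, −78 → −20 °C; then 1 M HCl, THF, 0 °C
Reagents that add atoms: none
Why: Stork–Danheiser sequence: the alkyllithium from I/Li exchange adds 1,2 to the vinylogous ester carbonyl, and dilute acid hydrolyses the enol ether with allylic transposition to the enone, while the now cross-conjugated (quinone-monoketal-like) dimethyl ketal survives.

Step 5
Reactants: 10 3,4-dimethoxybenzoyl chloride
Product: 11 bis(3,4-dimethoxybenzoyl) peroxide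
Conditions: 10 (2.0 equiv in total), 30% aq. H2O2 (1.0 equiv), NaOH (2.0 equiv), acetone/H2O, 0 °C
Reagents that add atoms: 3,4-dimethoxybenzoyl chloride (second equivalent of 10), COc1ccc(cc1OC)C(Cl)=O; hydrogen peroxide, OO
Why: Schotten–Baumann acylation of hydrogen peroxide on both oxygens by two molecules of the acid chloride gives the symmetrical diaroyl peroxide.

Step 6
Reactants: 9 3-[(3E)-5-hydroxy-3-methylpent-3-en-1-yl]-4,4-dimethoxy-2-methylcyclopent-2-en-1-one; 11 bis(3,4-dimethoxybenzoyl) peroxide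
Product: 12 (1R,3E)-1-(5,5-dimethoxy-2-methyl-3-oxocyclopent-1-en-1-yl)-5-hydroxy-3-methylpent-3-en-1-yl 3,4-dimethoxybenzoate
Conditions: 9-amino-9-deoxy-epi-quinine or 9-amino-9-deoxy-epi-quinidine (20 mol%; the pseudo-enantiomer that gives the (R)-ester), 2-fluorobenzoic acid (40 mol%), 2,6-di-tert-butyl-4-methylphenol (10 mol%), toluene, 25 °C
Reagents that add atoms: none
Why: Proposed new method: primary-amine dienamine γ-acyloxylation, in which the cinchona amine condenses with the C2 ketone, γ-deprotonation is possible only at the exocyclic C6 methylene (C4 is a ketal carbon), the dienamine attacks the peroxide O–O bond through C6 because the α-carbon C1 is fully substituted, and the protonated quinuclidine–carboxylate pair shields one face to set (6R) as the first stereocentre; the closest known reactions are the cinchona-primary-amine α-benzoyloxylation of cyclic ketones with benzoyl peroxide and the dienamine γ-functionalisation (vinylogous Michael addition) of β-alkyl cyclic enones.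

Step 7
Reactants: 12 (1R,3E)-1-(5,5-dimethoxy-2-methyl-3-oxocyclopent-1-en-1-yl)-5-hydroxy-3-methylpent-3-en-1-yl 3,4-dimethoxybenzoate
Product: 13 (1R)-1-(5,5-dimethoxy-2-methyl-3-oxocyclopent-1-en-1-yl)-2-[(2R,3R)-3-(hydroxymethyl)-2-methyloxiran-2-yl]ethyl 3,4-dimethoxybenzoate
Conditions: 1,2:4,5-di-O-isopropylidene-β-D-erythro-2,3-hexodiulo-2,6-pyranose (Shi ketone from D-fructose, 30 mol%), KHSO5, K2CO3, Bu4NHSO4, MeCN/CH2(OMe)2, aq. Na2B4O7 buffer (pH 10.5), 0 °C
Reagents that add atoms: potassium peroxymonosulfate (KHSO5), [K+].[O-]S(=O)(=O)OO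
Why: Shi epoxidation: the fructose-derived dioxirane transfers oxygen through the spiro transition state to one face of the E-trisubstituted olefin (catalyst control gives the 8R,9R trans-oxirane, the same sense as for 1-phenylcyclohexene and trans-β-methylstyrene), while the electron-poor tetrasubstituted enone is inert.

Step 8
Reactants: 13 (1R)-1-(5,5-dimethoxy-2-methyl-3-oxocyclopent-1-en-1-yl)-2-[(2R,3R)-3-(hydroxymethyl)-2-methyloxiran-2-yl]ethyl 3,4-dimethoxybenzoate
Product: 14 (1R)-1-(5,5-dimethoxy-2-methyl-3-oxocyclopent-1-en-1-yl)-2-[(2R,3S)-3-formyl-2-methyloxiran-2-yl]ethyl 3,4-dimethoxybenzoate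
Conditions: Dess–Martin periodinane, NaHCO3, CH2Cl2, 0 → 25 °C
Reagents that add atoms: none
Why: Dess–Martin oxidation of the primary epoxy alcohol under buffered neutral conditions gives the α,β-epoxy aldehyde without touching the oxirane or its stereocentres.

Step 9
Reactants: 14 (1R)-1-(5,5-dimethoxy-2-methyl-3-oxocyclopent-1-en-1-yl)-2-[(2R,3S)-3-formyl-2-methyloxiran-2-yl]ethyl 3,4-dimethoxybenzoate
Product: 16 (1R,5R,6R,8R,9R,10R)-8,9-epoxy-4,4-dimethoxy-1,8-dimethyl-2-oxo-10-(triethylsilyloxy)bicyclo[5.3.0]decan-6-yl 3,4-dimethoxybenzoate (core locants), via Cu aldolate 15 (not isolated)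
Conditions: [(Ph3P)CuH]6 (0.5 equiv), toluene, −40 → 0 °C; then Et3SiOTf, 2,6-lutidine, −78 °C
Reagents that add atoms: triethylsilyl trifluoromethanesulfonate, CC[Si](CC)(CC)OS(=O)(=O)C(F)(F)F
Why: Reductive aldol cyclisation: hydride adds to C5 anti to the C6 aroyloxy group in the 1,3-allylic-strain conformer (5R), and the copper enolate attacks the aldehyde anti to the oxirane C–O bond (Felkin–Anh, 10R) on the face opposite C6 (1R, trans ring fusion, which lets the trans-oxirane and the ring-fusion bond occupy the two high-torsion positions of the twist-chair), before the aldolate is silylated in the flask.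

Step 10
Reactants: 16 (1R,5R,6R,8R,9R,10R)-8,9-epoxy-4,4-dimethoxy-1,8-dimethyl-2-oxo-10-(triethylsilyloxy)bicyclo[5.3.0]decan-6-yl 3,4-dimethoxybenzoate
Product: 17 (1S,2S,5R,6R,8R,9R,10R)-8,9-epoxy-2-hydroxy-4,4-dimethoxy-1,8-dimethyl-10-(triethylsilyloxy)bicyclo[5.3.0]decan-6-yl 3,4-dimethoxybenzoate
Conditions: NaBH4, MeOH/THF, −20 °C
Reagents that add atoms: none
Why: Borohydride reduction of the cyclopentanone occurs from the face opposite the angular C1 methyl group, giving the C2 alcohol cis to that methyl (2S), as in 17-keto steroid reductions.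

Step 11
Reactants: 17 (1S,2S,5R,6R,8R,9R,10R)-8,9-epoxy-2-hydroxy-4,4-dimethoxy-1,8-dimethyl-10-(triethylsilyloxy)bicyclo[5.3.0]decan-6-yl 3,4-dimethoxybenzoate
Product: 18 (1S,2S,5R,6R,8R,9R,10R)-2-acetoxy-8,9-epoxy-4,4-dimethoxy-1,8-dimethyl-10-(triethylsilyloxy)bicyclo[5.3.0]decan-6-yl 3,4-dimethoxybenzoate
Conditions: Ac2O, DMAP, pyridine, CH2Cl2, 25 °C
Reagents that add atoms: acetic anhydride, CC(=O)OC(C)=O
Why: DMAP-catalysed acylation esterifies the only free hydroxyl group with retention at C2.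

Step 12
Reactants: 18 (1S,2S,5R,6R,8R,9R,10R)-2-acetoxy-8,9-epoxy-4,4-dimethoxy-1,8-dimethyl-10-(triethylsilyloxy)bicyclo[5.3.0]decan-6-yl 3,4-dimethoxybenzoate
Product: 19 (1S,2S,5R,6R,8R,9R,10R)-2-acetoxy-8,9-epoxy-1,8-dimethyl-4-oxo-10-(triethylsilyloxy)bicyclo[5.3.0]decan-6-yl 3,4-dimethoxybenzoate
Conditions: pyridinium p-toluenesulfonate, acetone/H2O (10:1), 25 °C
Reagents that add atoms: water, O
Why: Mild acid-catalysed hydrolysis of the now non-conjugated dimethyl ketal frees the C4 ketone under conditions that spare the oxirane, the silyl ether and both esters.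

Step 13
Reactants: 19 (1S,2S,5R,6R,8R,9R,10R)-2-acetoxy-8,9-epoxy-1,8-dimethyl-4-oxo-10-(triethylsilyloxy)bicyclo[5.3.0]decan-6-yl 3,4-dimethoxybenzoate
Product: 20 (1S,2S,4S,5R,6R,8R,9R,10R)-2-acetoxy-8,9-epoxy-4-hydroxy-1,8-dimethyl-4-(propan-2-yl)-10-(triethylsilyloxy)bicyclo[5.3.0]decan-6-yl 3,4-dimethoxybenzoate
Conditions: i-PrMgCl, CeCl3, THF, −78 °C
Reagents that add atoms: isopropylmagnesium chloride, CC(C)[Mg]Cl
Why: Imamoto organocerium 1,2-addition to the hindered, enolisable ketone proceeds from the face opposite the C5–C6 bond and the angular methyl group (4S) and is fast enough at −78 °C to leave the hindered acetate and the aryl ester untouched.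

Step 14
Reactants: 20 (1S,2S,4S,5R,6R,8R,9R,10R)-2-acetoxy-8,9-epoxy-4-hydroxy-1,8-dimethyl-4-(propan-2-yl)-10-(triethylsilyloxy)bicyclo[5.3.0]decan-6-yl 3,4-dimethoxybenzoate
Product: 21 (1R,2S,4S,5R,6R,8R,9R,10R)-2-acetoxy-8,9-epoxy-4,10-dihydroxy-1,8-dimethyl-4-(propan-2-yl)bicyclo[5.3.0]decan-6-yl 3,4-dimethoxybenzoate (CNP0197096.4)
Conditions: Et3N·3HF, MeCN, 0 → 25 °C
Reagents that add atoms: none
Why: Fluoride-mediated desilylation under non-basic conditions frees the C10 hydroxyl without acetyl migration from C2 or Payne rearrangement of the epoxy alcohol.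

## Compound list

1 | (2E)-3-methylpent-2-en-4-yn-1-ol | C#C/C(C)=C/CO | starting material
2 | (2E)-3-methylpenta-2,4-dien-1-ol | C=C/C(C)=C/CO | intermediate
3 | 9-[(3E)-5-(9-borabicyclo[3.3.1]nonan-9-yloxy)-3-methylpent-3-en-1-yl]-9-borabicyclo[3.3.1]nonane (bis-9-BBN borane adduct) | C(CC/C(C)=C/COB1C2CCCC1CCC2)B1C2CCCC1CCC2 | intermediate
4 | (2E)-5-iodo-3-methylpent-2-en-1-ol | ICC/C(C)=C/CO | intermediate
5 | 2-hydroxy-3-methylcyclopent-2-ene-1,4-dione (enol form of 3-methylcyclopentane-1,2,4-trione) | CC1=C(O)C(=O)CC1=O | starting material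
6 | 3,5,5-trimethoxy-2-methylcyclopent-2-en-1-one | COC1=C(C)C(=O)C(OC)(OC)C1 | intermediate
7 | lithium (2E)-5-lithio-3-methylpent-2-en-1-olate (dilithio alkoxide) | [Li]CC/C(C)=C/CO[Li] | intermediate
8 | dilithium 1-[(3E)-3-methyl-5-oxidopent-3-en-1-yl]-3,5,5-trimethoxy-2-methylcyclopent-2-en-1-olate (dilithium carbinolate adduct) | COC1=C(C)C(O[Li])(CC/C(C)=C/CO[Li])C(OC)(OC)C1 | intermediate
9 | 3-[(3E)-5-hydroxy-3-methylpent-3-en-1-yl]-4,4-dimethoxy-2-methylcyclopent-2-en-1-one | CC1=C(CC/C(C)=C/CO)C(OC)(OC)CC1=O | intermediate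
10 | 3,4-dimethoxybenzoyl chloride | COc1ccc(cc1OC)C(Cl)=O | starting material
11 | bis(3,4-dimethoxybenzoyl) peroxide | COc1ccc(cc1OC)C(=O)OOC(=O)c1ccc(OC)c(OC)c1 | intermediate
12 | (1R,3E)-1-(5,5-dimethoxy-2-methyl-3-oxocyclopent-1-en-1-yl)-5-hydroxy-3-methylpent-3-en-1-yl 3,4-dimethoxybenzoate | COc1ccc(C(=O)O[C@H](C/C(C)=C/CO)C2=C(C)C(=O)CC2(OC)OC)cc1OC | intermediate
13 | (1R)-1-(5,5-dimethoxy-2-methyl-3-oxocyclopent-1-en-1-yl)-2-[(2R,3R)-3-(hydroxymethyl)-2-methyloxiran-2-yl]ethyl 3,4-dimethoxybenzoate | COc1ccc(C(=O)O[C@H](C[C@@]3(C)O[C@@H]3CO)C2=C(C)C(=O)CC2(OC)OC)cc1OC | intermediate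
14 | (1R)-1-(5,5-dimethoxy-2-methyl-3-oxocyclopent-1-en-1-yl)-2-[(2R,3S)-3-formyl-2-methyloxiran-2-yl]ethyl 3,4-dimethoxybenzoate | COc1ccc(C(=O)O[C@H](C[C@@]3(C)O[C@@H]3C=O)C2=C(C)C(=O)CC2(OC)OC)cc1OC | intermediate
15 | Cu aldolate (C10 copper alkoxide corresponding to 16) | COc1ccc(C(=O)O[C@@H]2C[C@@]3(C)O[C@@H]3[C@H](O[Cu])[C@]3(C)C(=O)CC(OC)(OC)[C@@H]23)cc1OC | intermediate
16 | (1R,5R,6R,8R,9R,10R)-8,9-epoxy-4,4-dimethoxy-1,8-dimethyl-2-oxo-10-(triethylsilyloxy)bicyclo[5.3.0]decan-6-yl 3,4-dimethoxybenzoate | COc1ccc(C(=O)O[C@@H]2C[C@@]3(C)O[C@@H]3[C@H](O[Si](CC)(CC)CC)[C@]3(C)C(=O)CC(OC)(OC)[C@@H]23)cc1OC | intermediate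
17 | (1S,2S,5R,6R,8R,9R,10R)-8,9-epoxy-2-hydroxy-4,4-dimethoxy-1,8-dimethyl-10-(triethylsilyloxy)bicyclo[5.3.0]decan-6-yl 3,4-dimethoxybenzoate | COc1ccc(C(=O)O[C@@H]2C[C@@]3(C)O[C@@H]3[C@H](O[Si](CC)(CC)CC)[C@]3(C)[C@@H](O)CC(OC)(OC)[C@@H]23)cc1OC | intermediate
18 | (1S,2S,5R,6R,8R,9R,10R)-2-acetoxy-8,9-epoxy-4,4-dimethoxy-1,8-dimethyl-10-(triethylsilyloxy)bicyclo[5.3.0]decan-6-yl 3,4-dimethoxybenzoate | COc1ccc(C(=O)O[C@@H]2C[C@@]3(C)O[C@@H]3[C@H](O[Si](CC)(CC)CC)[C@]3(C)[C@@H](OC(C)=O)CC(OC)(OC)[C@@H]23)cc1OC | intermediate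
19 | (1S,2S,5R,6R,8R,9R,10R)-2-acetoxy-8,9-epoxy-1,8-dimethyl-4-oxo-10-(triethylsilyloxy)bicyclo[5.3.0]decan-6-yl 3,4-dimethoxybenzoate | COc1ccc(C(=O)O[C@@H]2C[C@@]3(C)O[C@@H]3[C@H](O[Si](CC)(CC)CC)[C@]3(C)[C@@H](OC(C)=O)CC(=O)[C@@H]23)cc1OC | intermediate
20 | (1S,2S,4S,5R,6R,8R,9R,10R)-2-acetoxy-8,9-epoxy-4-hydroxy-1,8-dimethyl-4-(propan-2-yl)-10-(triethylsilyloxy)bicyclo[5.3.0]decan-6-yl 3,4-dimethoxybenzoate | COc1ccc(C(=O)O[C@@H]2C[C@@]3(C)O[C@@H]3[C@H](O[Si](CC)(CC)CC)[C@]3(C)[C@@H](OC(C)=O)C[C@](O)(C(C)C)[C@@H]23)cc1OC | intermediate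
21 | (1R,2S,4S,5R,6R,8R,9R,10R)-2-acetoxy-8,9-epoxy-4,10-dihydroxy-1,8-dimethyl-4-(propan-2-yl)bicyclo[5.3.0]decan-6-yl 3,4-dimethoxybenzoate (CNP0197096.4) | COc1ccc(C(=O)O[C@@H]2C[C@@]3(C)O[C@@H]3[C@H](O)[C@]3(C)[C@@H](OC(C)=O)C[C@](O)(C(C)C)[C@@H]23)cc1OC | target

## Step count and risks

Total steps: 14. Longest linear sequence: 12 steps (steps 1, 2, 4, 6, 7, 8, 9, 10, 11, 12, 13, 14; steps 3 and 5 are side branches).

The three steps most likely to fail:

Step 6 (the proposed new γ-acyloxylation). Risks are α- versus γ-attack, oxidation of the amine catalyst by the peroxide, racemisation of 12 through renewed dienamine formation, and an unproven sense of induction (the pseudo-enantiomer of the amine is chosen by trial so that the drawn configuration forms). The fallback uses known chemistry only, sets out from 9 and comes back at 12. Silylation of 9 (TBSCl, imidazole, DMF) gives tert-butyldimethylsilyl ether of 9 F1. Thermodynamic dienolate oxygenation (t-BuOK, O2, P(OEt)3, THF/t-BuOH, −20 °C) gives racemic C6 carbinol silyl ether F2. Birman–Shiina acylative kinetic resolution (3,4-dimethoxybenzoic acid, pivalic anhydride, (R)-benzotetramisole [(R)-2-phenyl-2,3-dihydroimidazo[2,1-b]benzothiazole], i-Pr2NEt, CH2Cl2) esterifies only the (R)-carbinol, giving (6R)-aroyloxy silyl ether F3 in at most half the mass. HF·pyridine then returns 12.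

Step 9 (ring closure). The β-carbon C5 is tetrasubstituted and flanked by the ketal, so hydride delivery may be slow. The strained aldolate may undergo retro-aldol before silylation. The C5 face selectivity and the trans ring fusion rest on conformational arguments only. The fallback sets out from 14 and comes back at 16. It replaces the polar copper-hydride addition by a metal-hydride hydrogen-atom-transfer reductive aldol (cobalt bis(dipivaloylmethanate) Co(dpm)2 cat., PhSiH3, 1,2-dichloroethane, 25 °C, or Fe(acac)3, PhSiH3, EtOH). This radical–polar crossover tolerates fully substituted olefins and gives free C10 alcohol of 16 F4 after work-up. Et3SiOTf/2,6-lutidine at −78 °C then returns 16.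

Step 13 (late isopropyl addition). A branched nucleophile on a hindered ketone can give reduction by β-hydride transfer, enolisation with loss of the C6 or C2 acyloxy group, or attack on the acetate. The fallback sets out from 19 and comes back at 20. Isopropenylmagnesium bromide/CeCl3 (THF, −78 °C), a smaller sp2 nucleophile with no β-hydride, gives C4 isopropenyl carbinol F5. Hydroxyl-directed homogeneous hydrogenation (H2, Rh(PPh3)3Cl, benzene) then returns 20.

Further compounds
F1 | step 6 | tert-butyldimethylsilyl ether of 9 | CC1=C(CC/C(C)=C/CO[Si](C)(C)C(C)(C)C)C(OC)(OC)CC1=O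
F2 | step 6 | racemic C6 carbinol silyl ether | CC1=C(C(O)C/C(C)=C/CO[Si](C)(C)C(C)(C)C)C(OC)(OC)CC1=O
F3 | step 6 | (6R)-aroyloxy silyl ether | COc1ccc(C(=O)O[C@H](C/C(C)=C/CO[Si](C)(C)C(C)(C)C)C2=C(C)C(=O)CC2(OC)OC)cc1OC
F4 | step 9 | free C10 alcohol of 16 | COc1ccc(C(=O)O[C@@H]2C[C@@]3(C)O[C@@H]3[C@H](O)[C@]3(C)C(=O)CC(OC)(OC)[C@@H]23)cc1OC
F5 | step 13 | C4 isopropenyl carbinol | COc1ccc(C(=O)O[C@@H]2C[C@@]3(C)O[C@@H]3[C@H](O[Si](CC)(CC)CC)[C@]3(C)[C@@H](OC(C)=O)C[C@](O)(C(C)=C)[C@@H]23)cc1OC
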